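**Strategy.** The chain (C1 = ketone carbon) is cut between the bis-allylic methylene C7 and C8 of the skipped (5Z,8Z)-diene. Because C5=C6, C8=C9 and C17=C18 are all cis-disubstituted olefins, each is carried as an alkyne, which turns the C5=C6–C7–C8=C9 unit into a 1,4-diyne: C8 becomes a copper acetylide and C7 an SN2-active propargylic bromide. One copper-mediated C(sp)–C(sp3) coupling therefore joins the C8–C20 alkyne, which already holds the 15S silyl ether and the (11Z,13E)-diene, to the C1–C7 bromide bearing the silyl-protected acylphloroglucinol ring. A single Lindlar hydrogenation then sets three Z-olefins and fluoride removes all four silyl groups.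

Key step: step 12

Remark: chain atoms are numbered C1 (ketone carbon) to C20 (methyl). Compounds 3 and 5–9 are racemic at the THP acetal carbon and 8 is a diastereomer mixture; this is immaterial because both centres are gone after step 5.

**Step 1**
Reactants: 1 2,4,6-trihydroxybenzaldehyde
Product: 2 2,4,6-tris(triisopropylsilyloxy)benzaldehyde
Conditions: TIPSOTf, 2,6-lutidine, CH2Cl2, 0 °C to rt
Reagents that add atoms: triisopropylsilyl triflate, `CC(C)[Si](OS(=O)(=O)C(F)(F)F)(C(C)C)C(C)C`
Why: Phenol O-silylation with a silyl triflate and a hindered pyridine base should cap all three hydroxyls, including the ortho ones hydrogen-bonded to the formyl group, and TIPS ethers are chosen to survive Grignard, carbonate and hydrogenation conditions yet fall to fluoride at the end.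

**Step 2**
Reactants: 3 2-(prop-2-yn-1-yloxy)tetrahydro-2H-pyran; 4 1-bromo-3-chloropropane
Product: 6 2-[(6-chlorohex-2-yn-1-yl)oxy]tetrahydro-2H-pyran, via lithium acetylide 5 (not isolated)
Conditions: n-BuLi, THF, −78 °C; then 4, DMPU, −78 °C to rt
Reagents that add atoms: none
Why: SN2 alkylation of the alkynyllithium should occur selectively at the C–Br end of the dihalide, which installs C2–C4 and keeps the chloride for Grignard formation.

**Step 3**
Reactants: 6 2-[(6-chlorohex-2-yn-1-yl)oxy]tetrahydro-2H-pyran; 2 2,4,6-tris(triisopropylsilyloxy)benzaldehyde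
Product: 8 7-(tetrahydro-2H-pyran-2-yloxy)-1-[2,4,6-tris(triisopropylsilyloxy)phenyl]hept-5-yn-1-ol, via Grignard reagent 7 (not isolated)
Conditions: Mg, I2 (cat.), THF, 50 °C; then 2, THF, −78 to 0 °C; aq NH4Cl
Reagents that add atoms: none
Why: Grignard addition to the non-enolisable aldehyde should form the aryl–C1 carbinol, with low temperature and bulky TIPS groups disfavouring silyl migration to the new alkoxide; the carbinol centre forms as a racemate and is removed in step 4.

**Step 4**
Reactants: 8 7-(tetrahydro-2H-pyran-2-yloxy)-1-[2,4,6-tris(triisopropylsilyloxy)phenyl]hept-5-yn-1-ol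
Product: 9 7-(tetrahydro-2H-pyran-2-yloxy)-1-[2,4,6-tris(triisopropylsilyloxy)phenyl]hept-5-yn-1-one
Conditions: Dess–Martin periodinane, CH2Cl2, 0 °C to rt
Reagents that add atoms: none
Why: Dess–Martin oxidation should convert the hindered benzylic alcohol to the aryl ketone under near-neutral conditions that spare the THP acetal, the alkyne and the aryl silyl ethers.

**Step 5**
Reactants: 9 7-(tetrahydro-2H-pyran-2-yloxy)-1-[2,4,6-tris(triisopropylsilyloxy)phenyl]hept-5-yn-1-one
Product: 10 7-bromo-1-[2,4,6-tris(triisopropylsilyloxy)phenyl]hept-5-yn-1-one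
Conditions: CBr4, PPh3, CH2Cl2, 0 °C to rt
Reagents that add atoms: carbon tetrabromide, `BrC(Br)(Br)Br`
Why: Ph3P/CBr4 should convert the THP ether directly into the primary propargylic bromide through an oxyphosphonium ion (Appel-type bromination of a tetrahydropyranyl ether), so no separate acetal hydrolysis is needed.

**Step 6**
Reactants: 11 but-1-yne; 12 (S)-glycidyl trityl ether [(S)-2-(trityloxymethyl)oxirane]
Product: 14 (S)-1-(trityloxy)hept-4-yn-2-ol, via but-1-yn-1-yllithium 13 (not isolated)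
Conditions: n-BuLi, THF, −78 °C; BF3·OEt2; then 12, −78 °C; aq NH4Cl
Reagents that add atoms: none
Why: BF3-promoted opening of the terminal epoxide by the alkynyllithium (Yamaguchi–Hirao alkynylation) should take place at the unsubstituted CH2, so the future C15 centre is untouched and keeps the S configuration of the chiral-pool epoxide.

**Step 7**
Reactants: 14 (S)-1-(trityloxy)hept-4-yn-2-ol
Product: 15 (S)-tert-butyldimethyl{[1-(trityloxy)hept-4-yn-2-yl]oxy}silane
Conditions: TBSCl, imidazole, DMF, rt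
Reagents that add atoms: tert-butyldimethylsilyl chloride, `CC(C)(C)[Si](C)(C)Cl`
Why: Imidazole-promoted O-silylation should protect the secondary alcohol as a TBS ether that is stable to the ylide, carbonate and hydrogenation steps ahead.

**Step 8**
Reactants: 15 (S)-tert-butyldimethyl{[1-(trityloxy)hept-4-yn-2-yl]oxy}silane
Product: 16 (S)-2-[(tert-butyldimethylsilyl)oxy]hept-4-yn-1-ol
Conditions: p-TsOH·H2O (cat.), MeOH/CH2Cl2, 0 °C
Reagents that add atoms: none
Why: Acid-catalysed methanolysis should cleave the primary trityl ether through the stabilised trityl cation much faster than the secondary TBS ether (chemoselective detritylation).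

**Step 9**
Reactants: 16 (S)-2-[(tert-butyldimethylsilyl)oxy]hept-4-yn-1-ol; 17 (triphenylphosphoranylidene)acetaldehyde
Product: 19 (S,E)-4-[(tert-butyldimethylsilyl)oxy]non-2-en-6-ynal, via aldehyde 18 (not isolated)
Conditions: Dess–Martin periodinane, CH2Cl2, 0 °C to rt; then 17 (excess), rt to 40 °C
Reagents that add atoms: none
Why: Dess–Martin oxidation should give the configurationally labile α-silyloxy aldehyde, which is trapped in the same flask by the stabilised formyl ylide to give the E-enal (tandem oxidation–Wittig olefination), limiting epimerisation at C15.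

**Step 10**
Reactants: 20 (4-bromobut-1-yn-1-yl)trimethylsilane
Product: 21 triphenyl[4-(trimethylsilyl)but-3-yn-1-yl]phosphonium bromide
Conditions: PPh3, MeCN, reflux
Reagents that add atoms: triphenylphosphine, `c1ccc(cc1)P(c1ccccc1)c1ccccc1`
Why: SN2 quaternisation of the non-basic phosphine at the primary bromide should give the phosphonium salt without elimination.

**Step 11**
Reactants: 21 triphenyl[4-(trimethylsilyl)but-3-yn-1-yl]phosphonium bromide; 19 (S,E)-4-[(tert-butyldimethylsilyl)oxy]non-2-en-6-ynal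
Product: 24 tert-butyldimethyl{[(S,4Z,6E)-trideca-4,6-dien-1,10-diyn-8-yl]oxy}silane, via ylide 22 (not isolated), via TMS-alkyne 23 (not isolated)
Conditions: NaHMDS, THF/DMPU, −78 °C; 19, −78 to 0 °C; then MeOH, K2CO3 (cat.), rt
Reagents that add atoms: none
Why: The salt-free non-stabilised ylide should add to the enal under kinetic control to give the 11Z olefin beside the existing 13E olefin (Z-selective Wittig olefination), and carbonate in methanol then cleaves the C(sp)–Si bond in the same flask.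

**Step 12**
Reactants: 24 tert-butyldimethyl{[(S,4Z,6E)-trideca-4,6-dien-1,10-diyn-8-yl]oxy}silane; 10 7-bromo-1-[2,4,6-tris(triisopropylsilyloxy)phenyl]hept-5-yn-1-one
Product: 27 (11Z,13E,15S)-15-[(tert-butyldimethylsilyl)oxy]-1-[2,4,6-tris(triisopropylsilyloxy)phenyl]icosa-11,13-dien-5,8,17-triyn-1-one, via copper acetylide 25 (not isolated), via propargylic iodide 26 (not isolated)
Conditions: CuI, NaI, K2CO3, DMF, rt, argon
Reagents that add atoms: none
Why: Carbonate and CuI convert the only acidic C–H of 24, the terminal C(sp)–H at C8, into copper acetylide 25, while NaI turns bromide 10 into the more reactive iodide 26; 25 then displaces iodide at the primary propargylic carbon C7 (oxidative addition and reductive elimination at copper, net SN2) to form the C7–C8 bond. The closest known reaction type is the copper(I)-mediated coupling of terminal alkynes with propargylic halides used to assemble skipped polyynes on the way to polyunsaturated fatty acids. No ring is closed and no stereocentre is formed; C15 and the preformed 11Z,13E-diene are spectators. The step needs α (SN2) over γ (SN2′, allenyne) regioselectivity, which the unsubstituted primary CH2 terminus of 10 secures, and C- over O-alkylation, which the three TIPS ethers on the phloroglucinol ring secure. It also needs the doubly activated methylenes C7 and C10 not to isomerise to allenes, which a weak heterogeneous base at room temperature, without amine or alkoxide, should allow.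

**Step 13**
Reactants: 27 (11Z,13E,15S)-15-[(tert-butyldimethylsilyl)oxy]-1-[2,4,6-tris(triisopropylsilyloxy)phenyl]icosa-11,13-dien-5,8,17-triyn-1-one
Product: 28 (5Z,8Z,11Z,13E,15S,17Z)-15-[(tert-butyldimethylsilyl)oxy]-1-[2,4,6-tris(triisopropylsilyloxy)phenyl]icosa-5,8,11,13,17-pentaen-1-one
Conditions: H2 (1 atm), Lindlar catalyst, quinoline, EtOAc, 0 °C to rt, stopped after 3 equiv H2
Reagents that add atoms: none
Why: Lead-poisoned palladium with quinoline should deliver H2 syn to each alkyne and release the cis-alkene before further reduction (Lindlar semi-hydrogenation), setting the 5Z, 8Z and 17Z olefins in one operation while the conjugated diene and the aryl ketone react far more slowly.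

**Step 14**
Reactants: 28 (5Z,8Z,11Z,13E,15S,17Z)-15-[(tert-butyldimethylsilyl)oxy]-1-[2,4,6-tris(triisopropylsilyloxy)phenyl]icosa-5,8,11,13,17-pentaen-1-one
Product: 29 (5Z,8Z,11Z,13E,15S,17Z)-15-hydroxy-1-(2,4,6-trihydroxyphenyl)icosa-5,8,11,13,17-pentaen-1-one
Conditions: TBAF, AcOH, THF, 0 °C to rt
Reagents that add atoms: none
Why: Fluoride should cleave the three aryl O–Si bonds and the secondary TBS ether (fluoride-mediated desilylation), and the acetic acid buffer protects the acid- and base-sensitive dienyl carbinol and skipped polyene.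

**Compound list**

1 | 2,4,6-trihydroxybenzaldehyde | `O=Cc1c(O)cc(O)cc1O` | starting material
2 | 2,4,6-tris(triisopropylsilyloxy)benzaldehyde | `O=Cc1c(O[Si](C(C)C)(C(C)C)C(C)C)cc(O[Si](C(C)C)(C(C)C)C(C)C)cc1O[Si](C(C)C)(C(C)C)C(C)C` | intermediate
3 | 2-(prop-2-yn-1-yloxy)tetrahydro-2H-pyran (racemic) | `C#CCOC1CCCCO1` | starting material
4 | 1-bromo-3-chloropropane | `ClCCCBr` | starting material
5 | lithium acetylide of 3 (not isolated) | `[Li]C#CCOC1CCCCO1` | intermediate
6 | 2-[(6-chlorohex-2-yn-1-yl)oxy]tetrahydro-2H-pyran | `ClCCCC#CCOC1CCCCO1` | intermediate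
7 | [6-(tetrahydro-2H-pyran-2-yloxy)hex-4-yn-1-yl]magnesium chloride (not isolated) | `Cl[Mg]CCCC#CCOC1CCCCO1` | intermediate
8 | 7-(tetrahydro-2H-pyran-2-yloxy)-1-[2,4,6-tris(triisopropylsilyloxy)phenyl]hept-5-yn-1-ol (diastereomer mixture) | `OC(CCCC#CCOC1CCCCO1)c1c(O[Si](C(C)C)(C(C)C)C(C)C)cc(O[Si](C(C)C)(C(C)C)C(C)C)cc1O[Si](C(C)C)(C(C)C)C(C)C` | intermediate
9 | 7-(tetrahydro-2H-pyran-2-yloxy)-1-[2,4,6-tris(triisopropylsilyloxy)phenyl]hept-5-yn-1-one | `O=C(CCCC#CCOC1CCCCO1)c1c(O[Si](C(C)C)(C(C)C)C(C)C)cc(O[Si](C(C)C)(C(C)C)C(C)C)cc1O[Si](C(C)C)(C(C)C)C(C)C` | intermediate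
10 | 7-bromo-1-[2,4,6-tris(triisopropylsilyloxy)phenyl]hept-5-yn-1-one | `O=C(CCCC#CCBr)c1c(O[Si](C(C)C)(C(C)C)C(C)C)cc(O[Si](C(C)C)(C(C)C)C(C)C)cc1O[Si](C(C)C)(C(C)C)C(C)C` | intermediate
11 | but-1-yne | `CCC#C` | starting material
12 | (S)-glycidyl trityl ether | `C1[C@H](O1)COC(c2ccccc2)(c2ccccc2)c2ccccc2` | starting material
13 | but-1-yn-1-yllithium (not isolated) | `[Li]C#CCC` | intermediate
14 | (S)-1-(trityloxy)hept-4-yn-2-ol | `CCC#CC[C@H](O)COC(c1ccccc1)(c1ccccc1)c1ccccc1` | intermediate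
15 | (S)-tert-butyldimethyl{[1-(trityloxy)hept-4-yn-2-yl]oxy}silane | `CCC#CC[C@H](O[Si](C)(C)C(C)(C)C)COC(c1ccccc1)(c1ccccc1)c1ccccc1` | intermediate
16 | (S)-2-[(tert-butyldimethylsilyl)oxy]hept-4-yn-1-ol | `CCC#CC[C@H](O[Si](C)(C)C(C)(C)C)CO` | intermediate
17 | (triphenylphosphoranylidene)acetaldehyde | `O=CC=P(c1ccccc1)(c1ccccc1)c1ccccc1` | starting material
18 | (S)-2-[(tert-butyldimethylsilyl)oxy]hept-4-ynal (not isolated) | `CCC#CC[C@H](O[Si](C)(C)C(C)(C)C)C=O` | intermediate
19 | (S,E)-4-[(tert-butyldimethylsilyl)oxy]non-2-en-6-ynal | `CCC#CC[C@H](O[Si](C)(C)C(C)(C)C)/C=C/C=O` | intermediate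
20 | (4-bromobut-1-yn-1-yl)trimethylsilane | `C[Si](C)(C)C#CCCBr` | starting material
21 | triphenyl[4-(trimethylsilyl)but-3-yn-1-yl]phosphonium bromide | `C[Si](C)(C)C#CCC[P+](c1ccccc1)(c1ccccc1)c1ccccc1.[Br-]` | intermediate
22 | triphenyl[4-(trimethylsilyl)but-3-yn-1-ylidene]phosphorane (not isolated) | `C[Si](C)(C)C#CCC=P(c1ccccc1)(c1ccccc1)c1ccccc1` | intermediate
23 | tert-butyldimethyl{[(S,4Z,6E)-1-(trimethylsilyl)trideca-4,6-dien-1,10-diyn-8-yl]oxy}silane (not isolated) | `CCC#CC[C@H](O[Si](C)(C)C(C)(C)C)/C=C/C=C\CC#C[Si](C)(C)C` | intermediate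
24 | tert-butyldimethyl{[(S,4Z,6E)-trideca-4,6-dien-1,10-diyn-8-yl]oxy}silane | `CCC#CC[C@H](O[Si](C)(C)C(C)(C)C)/C=C/C=C\CC#C` | intermediate
25 | copper(I) acetylide of 24 (not isolated) | `CCC#CC[C@H](O[Si](C)(C)C(C)(C)C)/C=C/C=C\CC#C[Cu]` | intermediate
26 | 7-iodo-1-[2,4,6-tris(triisopropylsilyloxy)phenyl]hept-5-yn-1-one (not isolated) | `O=C(CCCC#CCI)c1c(O[Si](C(C)C)(C(C)C)C(C)C)cc(O[Si](C(C)C)(C(C)C)C(C)C)cc1O[Si](C(C)C)(C(C)C)C(C)C` | intermediate
27 | (11Z,13E,15S)-15-[(tert-butyldimethylsilyl)oxy]-1-[2,4,6-tris(triisopropylsilyloxy)phenyl]icosa-11,13-dien-5,8,17-triyn-1-one | `CCC#CC[C@H](O[Si](C)(C)C(C)(C)C)/C=C/C=C\CC#CCC#CCCCC(=O)c1c(O[Si](C(C)C)(C(C)C)C(C)C)cc(O[Si](C(C)C)(C(C)C)C(C)C)cc1O[Si](C(C)C)(C(C)C)C(C)C` | intermediate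
28 | (5Z,8Z,11Z,13E,15S,17Z)-15-[(tert-butyldimethylsilyl)oxy]-1-[2,4,6-tris(triisopropylsilyloxy)phenyl]icosa-5,8,11,13,17-pentaen-1-one | `CC/C=C\C[C@H](O[Si](C)(C)C(C)(C)C)/C=C/C=C\C/C=C\C/C=C\CCCC(=O)c1c(O[Si](C(C)C)(C(C)C)C(C)C)cc(O[Si](C(C)C)(C(C)C)C(C)C)cc1O[Si](C(C)C)(C(C)C)C(C)C` | intermediate
29 | (5Z,8Z,11Z,13E,15S,17Z)-15-hydroxy-1-(2,4,6-trihydroxyphenyl)icosa-5,8,11,13,17-pentaen-1-one | `CC/C=C\C[C@H](O)/C=C/C=C\C/C=C\C/C=C\CCCC(=O)c1c(O)cc(O)cc1O` | target

**Totals.** Total step count: 14. Longest linear sequence: 8 steps (steps 6, 7, 8, 9, 11, 12, 13, 14).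

**Steps most likely to fail**

Step 12 (key coupling). What may go wrong: carbonate-induced prototropic isomerisation of the C10 methylene of 24, which lies between the alkyne and the diene, to allenic or conjugated isomers competes with cupration and alkylation. The fallback sets out from 10 and 19 and joins the large fragments by a Wittig reaction instead. Bromide 10 is coupled under the same copper conditions (CuI, NaI, K2CO3, DMF) with but-3-yn-1-ol, a robust small alkyne, to give 11-hydroxy-1-[2,4,6-tris(triisopropylsilyloxy)phenyl]undeca-5,8-diyn-1-one F1. Iodine, triphenylphosphine and imidazole convert it to 11-iodo-1-[2,4,6-tris(triisopropylsilyloxy)phenyl]undeca-5,8-diyn-1-one F2, and triphenylphosphine in warm acetonitrile gives {11-oxo-11-[2,4,6-tris(triisopropylsilyloxy)phenyl]undeca-3,6-diyn-1-yl}triphenylphosphonium iodide F3. Its ylide (NaHMDS, THF, −78 °C) is condensed with enal 19 in a Z-selective Wittig reaction that forms C11=C12 and comes back to the route at 27.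

Step 13 (triple semi-hydrogenation). What may go wrong: over-reduction or Z-to-E isomerisation of the conjugated 11Z,13E-diene on palladium while the last alkyne is still being consumed. The fallback avoids any hydrogenation once the diene exists; it sets out from 10 and 19. Diynol F1, made from 10 as described above, is semi-hydrogenated over Lindlar catalyst at the fragment stage to (5Z,8Z)-11-hydroxy-1-[2,4,6-tris(triisopropylsilyloxy)phenyl]undeca-5,8-dien-1-one F4. This is converted with I2/PPh3/imidazole to (5Z,8Z)-11-iodo-1-[2,4,6-tris(triisopropylsilyloxy)phenyl]undeca-5,8-dien-1-one F5 and then with PPh3 to {(3Z,6Z)-11-oxo-11-[2,4,6-tris(triisopropylsilyloxy)phenyl]undeca-3,6-dien-1-yl}triphenylphosphonium iodide F6. Enal 19 is semi-hydrogenated (Lindlar, quinoline) to (S,2E,6Z)-4-[(tert-butyldimethylsilyl)oxy]nona-2,6-dienal F7. Z-selective Wittig reaction of the ylide from F6 with F7 comes back to the route at 28.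

Step 11 (Wittig olefination and desilylation). What may go wrong: erosion of Z-selectivity at C11=C12 through equilibration of the Wittig intermediates with the conjugated enal, or base-induced isomerisation of the homopropargylic ylide. The fallback sets the 11Z geometry by reduction instead of olefination; it sets out from 19. Lithiated trimethylsilyldiazomethane (Colvin homologation, THF, −78 to 0 °C) converts the aldehyde to the terminal enyne tert-butyl{[(S,E)-dec-3-en-1,7-diyn-5-yl]oxy}dimethylsilane F8. Copper-mediated coupling with 3-bromo-1-(trimethylsilyl)prop-1-yne (CuI, NaI, K2CO3, DMF) gives tert-butyldimethyl{[(S,E)-1-(trimethylsilyl)tridec-6-en-1,4,10-triyn-8-yl]oxy}silane F9. Zn(Cu/Ag) in aqueous methanol reduces only the alkyne conjugated with the 13E olefin and comes back to the route at 23, which is desilylated to 24 as in step 11.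

**Further compounds**

F1 | step 12 | 11-hydroxy-1-[2,4,6-tris(triisopropylsilyloxy)phenyl]undeca-5,8-diyn-1-one | `OCCC#CCC#CCCCC(=O)c1c(O[Si](C(C)C)(C(C)C)C(C)C)cc(O[Si](C(C)C)(C(C)C)C(C)C)cc1O[Si](C(C)C)(C(C)C)C(C)C`
F2 | step 12 | 11-iodo-1-[2,4,6-tris(triisopropylsilyloxy)phenyl]undeca-5,8-diyn-1-one | `ICCC#CCC#CCCCC(=O)c1c(O[Si](C(C)C)(C(C)C)C(C)C)cc(O[Si](C(C)C)(C(C)C)C(C)C)cc1O[Si](C(C)C)(C(C)C)C(C)C`
F3 | step 12 | {11-oxo-11-[2,4,6-tris(triisopropylsilyloxy)phenyl]undeca-3,6-diyn-1-yl}triphenylphosphonium iodide | `O=C(CCCC#CCC#CCC[P+](c2ccccc2)(c2ccccc2)c2ccccc2)c1c(O[Si](C(C)C)(C(C)C)C(C)C)cc(O[Si](C(C)C)(C(C)C)C(C)C)cc1O[Si](C(C)C)(C(C)C)C(C)C.[I-]`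
F4 | step 13 | (5Z,8Z)-11-hydroxy-1-[2,4,6-tris(triisopropylsilyloxy)phenyl]undeca-5,8-dien-1-one | `OCC/C=C\C/C=C\CCCC(=O)c1c(O[Si](C(C)C)(C(C)C)C(C)C)cc(O[Si](C(C)C)(C(C)C)C(C)C)cc1O[Si](C(C)C)(C(C)C)C(C)C`
F5 | step 13 | (5Z,8Z)-11-iodo-1-[2,4,6-tris(triisopropylsilyloxy)phenyl]undeca-5,8-dien-1-one | `ICC/C=C\C/C=C\CCCC(=O)c1c(O[Si](C(C)C)(C(C)C)C(C)C)cc(O[Si](C(C)C)(C(C)C)C(C)C)cc1O[Si](C(C)C)(C(C)C)C(C)C`
F6 | step 13 | {(3Z,6Z)-11-oxo-11-[2,4,6-tris(triisopropylsilyloxy)phenyl]undeca-3,6-dien-1-yl}triphenylphosphonium iodide | `O=C(CCC/C=C\C/C=C\CC[P+](c2ccccc2)(c2ccccc2)c2ccccc2)c1c(O[Si](C(C)C)(C(C)C)C(C)C)cc(O[Si](C(C)C)(C(C)C)C(C)C)cc1O[Si](C(C)C)(C(C)C)C(C)C.[I-]`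
F7 | step 13 | (S,2E,6Z)-4-[(tert-butyldimethylsilyl)oxy]nona-2,6-dienal | `CC/C=C\C[C@H](O[Si](C)(C)C(C)(C)C)/C=C/C=O`
F8 | step 11 | tert-butyl{[(S,E)-dec-3-en-1,7-diyn-5-yl]oxy}dimethylsilane | `CCC#CC[C@H](O[Si](C)(C)C(C)(C)C)/C=C/C#C`
F9 | step 11 | tert-butyldimethyl{[(S,E)-1-(trimethylsilyl)tridec-6-en-1,4,10-triyn-8-yl]oxy}silane | `CCC#CC[C@H](O[Si](C)(C)C(C)(C)C)/C=C/C#CCC#C[Si](C)(C)C`
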